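The retrosynthesis removes the three esters first (the C12 butanoate through Mitsunobu inversion of a 12-epi alcohol), then cuts C4–C5 of the ten-membered ring (B-alkyl Suzuki), C8–C17 of the lactone (samarium Reformatsky), C6–C7, C7–C8/C8–C9 (a dithiane ester serves as C8 acyl anion carrying C7), C2–C3, and last C1–C14 and C10–C11.
The enabling feature is the six-membered ring C1/C10–C14: quaternary C1 (methyl, C2), C10 (H, C9) and C11 (methyl) lie in a row beside the C12 oxygen, which is the imprint of a 2-silyloxydiene (C11–C14) on an E α-methyl enal (C2–C1–C10–C9).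
Forward order: cyclohexene by Diels–Alder; C3/C4 onto C2; enone and C12 alcohol; C8, C7 and C5/C6/C16 onto C9; Z vinyl iodide; lactone; ten-membered ring; esters.
Stereochemistry: C1, C10 and C11 come from the catalysed cycloaddition, C2 and C7 from CBS reductions, C9 from a Felkin–Anh aldol, C8 and C17 are relayed from C7 during lactone closure, and C12 is set by hydride attack on the open face followed by SN2 inversion.

Key step: step 3

Remark: locants are the briarane numbers of the target (C15 = methyl on C1, C16 = methyl on C5, C18 = methyl on C17, C19 = lactone carbonyl, C20 = methyl on C11); β is the face of the six-membered ring that carries C15, C9 and C20, α the face that carries C2.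
Assumption: the (R)-configured oxazaborolidinium ion is taken to leave open the enal face that leads to (1S,10S)-6; if the sense were opposite, the (S)-catalyst would be used with no other change.

Step 1
Reactants: 1 pent-1-en-3-one
Product: 2 (Z)-3-(tert-butyldimethylsilyloxy)penta-1,3-diene
Conditions: TBSOTf, Et3N, Et2O, 0 °C
Reagents that add atoms: tert-butyldimethylsilyl triflate, CC(C)(C)[Si](C)(C)OS(=O)(=O)C(F)(F)F
Why: O-silylation under soft enolisation (silyl triflate and tertiary amine) gives the dienyl silyl ether, and the Z enol ether geometry usual for ethyl ketones places the C20 methyl on the outside of the s-cis diene.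

Step 2
Reactants: 3 (tert-butyldimethylsilyloxy)acetaldehyde; 4 2-(triphenylphosphoranylidene)propanal
Product: 5 (E)-4-(tert-butyldimethylsilyloxy)-2-methylbut-2-enal
Conditions: toluene, 80 °C
Reagents that add atoms: none
Why: Wittig olefination with the stabilised formyl ylide is E-selective, and the product enal is too weak an electrophile to react a second time.

Step 3
Reactants: 2 (Z)-3-(tert-butyldimethylsilyloxy)penta-1,3-diene; 5 (E)-4-(tert-butyldimethylsilyloxy)-2-methylbut-2-enal
Product: 6 (1S,5R,6S)-4-(tert-butyldimethylsilyloxy)-6-[(tert-butyldimethylsilyloxy)methyl]-1,5-dimethylcyclohex-3-ene-1-carbaldehyde (ring carbons 1, 5, 6 = briarane C1, C11, C10; formyl = C2; C12 silyl enol ether)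
Conditions: (R)-B-(o-tolyl) oxazaborolidinium triflimide [C24H25BNO][N(SO2CF3)2] from (R)-diphenylprolinol (20 mol%), CH2Cl2, −78 → −40 °C
Reagents that add atoms: none
Why: The cationic oxazaborolidine binds the formyl oxygen of s-trans 5 and the silyloxydiene adds in a concerted, asynchronous [4+2] cycloaddition, the closest known type being the oxazaborolidinium-catalysed Diels–Alder reaction of 2-silyloxydienes with 2-substituted enals. The six-membered ring closes in one suprafacial event in which C14 bonds to C1 and C11 to C10. The enol ether makes C11 the nucleophilic diene terminus and the activated enal makes C10 the electrophilic carbon, which fixes the regiochemistry. C1 and C10 keep the E geometry of 5 (C2 trans to C9), and their absolute configuration comes from the catalyst, whose aryl groups cover one face of the bound enal. C11 is set by the Z enol ether (methyl outside) together with the exo-formyl orientation, in which C15 and the CH2OTBS arm lie under the diene so that C20, C9 and C15 end on one face. The step needs exo-formyl selectivity, and what should secure it is the bulk of the catalyst-bound formyl group on the fully substituted C1, which avoids the space below the diene.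

Step 4
Reactants: 6 Diels–Alder adduct; 7 ethynylmagnesium bromide
Product: 8 ethynyl carbinols at C2 (both C2 epimers)
Conditions: HC≡CMgBr, THF, −78 → 0 °C; aq NH4Cl
Reagents that add atoms: none
Why: Grignard addition of the small ethynyl nucleophile to the neopentylic aldehyde leaves the silyl enol ether intact, and the C2 configuration is left open because the carbinol is oxidised in the next step.

Step 5
Reactants: 8 ethynyl carbinols
Product: 9 C2 ethynyl ketone
Conditions: Dess–Martin periodinane, NaHCO3, CH2Cl2, 0 °C → rt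
Reagents that add atoms: none
Why: Dess–Martin oxidation under bicarbonate buffer converges both propargylic alcohols to one ynone while the acid-labile enol ether survives.

Step 6
Reactants: 9 C2 ethynyl ketone
Product: 10 (2R)-propargylic alcohol
Conditions: (S)-2-methyl-CBS-oxazaborolidine (C18H20BNO, 20 mol%), catecholborane, toluene, −78 °C; MeOH, aq NaHCO3
Reagents that add atoms: none
Why: CBS reduction treats the fully substituted C1 as the large and the ethynyl group as the small substituent, so the (S)-catalyst should give the 2R carbinol by reagent control, and catecholborane at low temperature spares the enol ether.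

Step 7
Reactants: 10 (2R)-propargylic alcohol
Product: 11 (2R)-allylic alcohol (C3=C4 vinyl group)
Conditions: H2 (1 atm), Pd/CaCO3 poisoned with Pb(OAc)2 (Lindlar catalyst), quinoline, EtOAc, rt
Reagents that add atoms: none
Why: Lindlar semihydrogenation stops at the terminal alkene that will later carry boron to C4, and the trisubstituted enol ether is not reduced.

Step 8
Reactants: 11 (2R)-allylic alcohol
Product: 12 2-O-TBS ether of 11
Conditions: TBSOTf, 2,6-lutidine, CH2Cl2, −78 → 0 °C
Reagents that add atoms: tert-butyldimethylsilyl triflate, CC(C)(C)[Si](C)(C)OS(=O)(=O)C(F)(F)F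
Why: Silylation with the silyl triflate and a hindered pyridine base protects the hindered allylic alcohol before the palladium and hydride steps.

Step 9
Reactants: 12 2-O-TBS silyl enol ether
Product: 13 C13=C14 enone (C12 ketone)
Conditions: Pd(OAc)2 (1.1 equiv), MeCN, 40 °C
Reagents that add atoms: none
Why: Saegusa–Ito oxidation converts the C12 silyl enol ether into an oxa-π-allyl palladium species that can lose a β-hydride only from C14, giving the enone without base and so without risk to the C11 centre.

Step 10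
Reactants: 13 enone
Product: 14 (12S)-allylic alcohol (hydroxyl cis to the C11 methyl)
Conditions: i-Bu2AlH, toluene, −78 °C; aq potassium sodium tartrate
Reagents that add atoms: none
Why: In this 1,2-reduction of the enone by a bulky aluminium hydride the axial CH2OTBS arm on C10 blocks the β face of the carbonyl, so hydride should enter from the α face and give the 12S alcohol, the epimer wanted for the final inversion.

Step 11
Reactants: 14 (12S)-allylic alcohol
Product: 15 2,9,12-tris-O-TBS ether
Conditions: TBSOTf, 2,6-lutidine, CH2Cl2, 0 °C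
Reagents that add atoms: tert-butyldimethylsilyl triflate, CC(C)(C)[Si](C)(C)OS(=O)(=O)C(F)(F)F
Why: Silyl triflate silylation caps the allylic alcohol so that C9 can be oxidised alone.

Step 12
Reactants: 15 tris-O-TBS ether
Product: 16 C9 primary alcohol
Conditions: HF·pyridine, pyridine, THF, 0 °C
Reagents that add atoms: none
Why: Selective desilylation: buffered fluoride cleaves the primary silyl ether much faster than the two hindered secondary ones.

Step 13
Reactants: 16 C9 primary alcohol
Product: 17 C9 aldehyde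
Conditions: Dess–Martin periodinane, NaHCO3, CH2Cl2, 0 °C
Reagents that add atoms: none
Why: Dess–Martin oxidation gives the aldehyde under buffered conditions that do not epimerise C10.

Step 14
Reactants: 17 C9 aldehyde; 18 ethyl 1,3-dithiane-2-carboxylate
Product: 20 (9R)-aldol adduct (C8 as dithiane, C7 as ethyl ester), via lithium enolate 19 (not isolated)
Conditions: 18, LiN(i-Pr)2, THF, −78 °C; then 17, −78 °C; AcOH quench at −78 °C
Reagents that add atoms: none
Why: Aldol addition of the sulfur-stabilised ester enolate, an acyl-anion equivalent for C8 that already carries C7, should follow Felkin–Anh attack anti to the fully substituted C1 and past H10 to set 9R, and the cold acid quench prevents retro-aldol.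

Step 15
Reactants: 20 (9R)-aldol adduct
Product: 21 9-O-TBS ether of 20
Conditions: TBSOTf, 2,6-lutidine, CH2Cl2, −78 → 0 °C
Reagents that add atoms: tert-butyldimethylsilyl triflate, CC(C)(C)[Si](C)(C)OS(=O)(=O)C(F)(F)F
Why: Silyl triflate silylation blocks retro-aldol cleavage and protects O9 for the organometallic steps.

Step 16
Reactants: 21 9-O-TBS ester; 22 prop-1-ynyllithium
Product: 23 C7 ynone (C7 ketone joined to C6≡C5–C16)
Conditions: 22, BF3·OEt2, THF, −78 °C
Reagents that add atoms: none
Why: BF3-promoted acylation of an alkynyllithium by an ester stops at the ketone stage because the boron-bound tetrahedral adduct collapses only on work-up.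

Step 17
Reactants: 23 C7 ynone
Product: 24 (7S)-propargylic alcohol
Conditions: (R)-2-methyl-CBS-oxazaborolidine (C18H20BNO, 30 mol%), catecholborane, toluene, −78 → −40 °C; MeOH, aq NaHCO3
Reagents that add atoms: none
Why: CBS reduction with the dithiane carbon C8 as the large and the propynyl group as the small substituent should give the 7S alcohol from the (R)-catalyst by reagent control.

Step 18
Reactants: 24 (7S)-propargylic alcohol
Product: 26 (7S,5Z)-vinyl iodide (iodine on C5 cis to C7), via vinylalanate 25 (not isolated)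
Conditions: NaAlH2(OCH2CH2OCH3)2, THF, 0 °C → rt; EtOAc; then I2, THF, −78 °C
Reagents that add atoms: iodine, II
Why: Hydroxyl-directed trans-hydroalumination of the propargylic alcohol places aluminium on C5 in a five-membered alanate, and iodinolysis with retention gives the Z vinyl iodide in which iodine, later replaced by C4, is cis to C7.

Step 19
Reactants: 26 (7S,5Z)-vinyl iodide; 27 2-bromopropanoyl bromide
Product: 28 7-O-(2-bromopropanoyl) ester (both CHBr epimers)
Conditions: 27, pyridine, DMAP (cat.), CH2Cl2, 0 °C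
Reagents that add atoms: none
Why: Acylation of the hindered allylic alcohol by the acid bromide installs C17–C19, and the racemic reagent suffices because the CHBr centre is lost on enolate formation.

Step 20
Reactants: 28 bromopropanoate
Product: 29 C8 ketone (α-acyloxy ketone)
Conditions: PhI(OCOCF3)2, NaHCO3, MeCN/H2O (9:1), 0 °C
Reagents that add atoms: water, O
Why: Oxidative dethioacetalisation by the hypervalent iodine reagent unmasks the C8 ketone quickly at 0 °C without touching the alkenes, the vinyl iodide or the bromo ester.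

Step 21
Reactants: 29 C8 ketone
Product: 30 (7S,8S,17R)-hydroxy lactone
Conditions: SmI2 (2.2 equiv), THF, −78 °C; aq NH4Cl
Reagents that add atoms: none
Why: In this intramolecular Reformatsky reaction SmI2 reduces the α-bromo ester to a samarium enolate that adds to the neighbouring ketone, and as the lactone closes the C6 alkenyl group on C7 and the C18 methyl should both turn away from the bulky C9 branch, giving C6 trans to C9 (8S) and the methyl cis to the new hydroxyl (17R).

Step 22
Reactants: 30 hydroxy lactone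
Product: 32 12-epi tricycle (ten-membered ring closed, tris-TBS ether), via C4 alkylborane 31 (not isolated)
Conditions: 9-BBN (3 equiv), THF, rt; then added slowly to Pd(dppf)Cl2 (20 mol%), AsPh3, Cs2CO3, DMF/THF/H2O, rt (final 0.002 M)
Reagents that add atoms: none
Why: Hydroboration of the terminal alkene puts boron on C4, and an intramolecular B-alkyl Suzuki–Miyaura coupling with the vinyl iodide at high dilution closes the ten-membered ring with retention of the Z geometry at C5=C6.

Step 23
Reactants: 32 12-epi tricycle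
Product: 33 12-epi tetraol
Conditions: HF·pyridine, THF, 0 °C → rt
Reagents that add atoms: none
Why: Fluoride-mediated desilylation under buffered HF removes all three silyl ethers and leaves the lactone and the alkenes untouched.

Step 24
Reactants: 33 12-epi tetraol
Product: 34 12-butanoate (12R) with free hydroxyls at C2, C8 and C9
Conditions: n-PrCO2H, PPh3, DIAD, toluene, 0 °C → rt
Reagents that add atoms: butanoic acid, CCCC(=O)O
Why: Mitsunobu esterification should occur only at the allylic C12 hydroxyl, since the C2 and C9 hydroxyls are flanked by fully substituted carbons and the C8 hydroxyl is tertiary, and SN2 displacement inverts C12 to the 12R butanoate.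

Step 25
Reactants: 34 12-butanoate
Product: 35 CNP0211702.1
Conditions: Ac2O, pyridine, DMAP (cat.), CH2Cl2, rt
Reagents that add atoms: acetic anhydride, CC(=O)OC(C)=O
Why: DMAP-catalysed acetylation esterifies the two secondary alcohols, while the tertiary C8 hydroxyl is too hindered to react under these conditions.

Compound list
1 | pent-1-en-3-one | CCC(=O)C=C | starting material
2 | (Z)-3-(tert-butyldimethylsilyloxy)penta-1,3-diene | C=C/C(O[Si](C)(C)C(C)(C)C)=C/C | intermediate
3 | (tert-butyldimethylsilyloxy)acetaldehyde | CC(C)(C)[Si](C)(C)OCC=O | starting material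
4 | 2-(triphenylphosphoranylidene)propanal | CC(C=O)=P(c1ccccc1)(c1ccccc1)c1ccccc1 | starting material
5 | (E)-4-(tert-butyldimethylsilyloxy)-2-methylbut-2-enal | O=C/C(C)=C/CO[Si](C)(C)C(C)(C)C | intermediate
6 | (1S,5R,6S)-4-(tert-butyldimethylsilyloxy)-6-[(tert-butyldimethylsilyloxy)methyl]-1,5-dimethylcyclohex-3-ene-1-carbaldehyde | CC(C)(C)[Si](C)(C)OC1=CC[C@@](C=O)(C)[C@H]([C@H]1C)CO[Si](C)(C)C(C)(C)C | intermediate
7 | ethynylmagnesium bromide | C#C[Mg]Br | starting material
8 | ethynyl carbinols: 6 with the formyl group turned into CH(OH)C≡CH, both C2 epimers | CC(C)(C)[Si](C)(C)OC1=CC[C@@](C(O)C#C)(C)[C@H]([C@H]1C)CO[Si](C)(C)C(C)(C)C | intermediate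
9 | C2 ethynyl ketone | CC(C)(C)[Si](C)(C)OC1=CC[C@@](C(=O)C#C)(C)[C@H]([C@H]1C)CO[Si](C)(C)C(C)(C)C | intermediate
10 | (2R)-propargylic alcohol | CC(C)(C)[Si](C)(C)OC1=CC[C@@]([C@H](O)C#C)(C)[C@H]([C@H]1C)CO[Si](C)(C)C(C)(C)C | intermediate
11 | (2R)-allylic alcohol with the C3=C4 vinyl group | CC(C)(C)[Si](C)(C)OC1=CC[C@@]([C@H](O)C=C)(C)[C@H]([C@H]1C)CO[Si](C)(C)C(C)(C)C | intermediate
12 | 2-O-TBS ether of 11 | CC(C)(C)[Si](C)(C)OC1=CC[C@@]([C@H](O[Si](C)(C)C(C)(C)C)C=C)(C)[C@H]([C@H]1C)CO[Si](C)(C)C(C)(C)C | intermediate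
13 | cyclohex-13-en-12-one (enone) with 2-O-TBS and 9-O-TBS | O=C1C=C[C@@]([C@H](O[Si](C)(C)C(C)(C)C)C=C)(C)[C@H]([C@H]1C)CO[Si](C)(C)C(C)(C)C | intermediate
14 | (12S)-allylic alcohol, hydroxyl cis to the C11 methyl | O[C@H]1C=C[C@@]([C@H](O[Si](C)(C)C(C)(C)C)C=C)(C)[C@H]([C@H]1C)CO[Si](C)(C)C(C)(C)C | intermediate
15 | 2,9,12-tris-O-TBS ether | CC(C)(C)[Si](C)(C)O[C@H]1C=C[C@@]([C@H](O[Si](C)(C)C(C)(C)C)C=C)(C)[C@H]([C@H]1C)CO[Si](C)(C)C(C)(C)C | intermediate
16 | C9 primary alcohol (2,12-bis-O-TBS) | CC(C)(C)[Si](C)(C)O[C@H]1C=C[C@@]([C@H](O[Si](C)(C)C(C)(C)C)C=C)(C)[C@H]([C@H]1C)CO | intermediate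
17 | C9 aldehyde | CC(C)(C)[Si](C)(C)O[C@H]1C=C[C@@]([C@H](O[Si](C)(C)C(C)(C)C)C=C)(C)[C@H]([C@H]1C)C=O | intermediate
18 | ethyl 1,3-dithiane-2-carboxylate | CCOC(=O)C1SCCCS1 | starting material
19 | lithium enolate of 18 | [Li+].CCOC([O-])=C1SCCCS1 | intermediate (not isolated)
20 | (9R)-aldol adduct: C9 carbinol, C8 as 1,3-dithiane, C7 as ethyl ester | CC(C)(C)[Si](C)(C)O[C@H]1C=C[C@@]([C@H](O[Si](C)(C)C(C)(C)C)C=C)(C)[C@H]([C@H]1C)[C@@H](O)C2(SCCCS2)C(=O)OCC | intermediate
21 | 9-O-TBS ether of 20 | CC(C)(C)[Si](C)(C)O[C@H]1C=C[C@@]([C@H](O[Si](C)(C)C(C)(C)C)C=C)(C)[C@H]([C@H]1C)[C@@H](O[Si](C)(C)C(C)(C)C)C2(SCCCS2)C(=O)OCC | intermediate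
22 | prop-1-ynyllithium | [Li]C#CC | starting material
23 | C7 ynone (C7 ketone joined to C6≡C5–C16) | CC(C)(C)[Si](C)(C)O[C@H]1C=C[C@@]([C@H](O[Si](C)(C)C(C)(C)C)C=C)(C)[C@H]([C@H]1C)[C@@H](O[Si](C)(C)C(C)(C)C)C2(SCCCS2)C(=O)C#CC | intermediate
24 | (7S)-propargylic alcohol | CC(C)(C)[Si](C)(C)O[C@H]1C=C[C@@]([C@H](O[Si](C)(C)C(C)(C)C)C=C)(C)[C@H]([C@H]1C)[C@@H](O[Si](C)(C)C(C)(C)C)C2(SCCCS2)[C@@H](O)C#CC | intermediate
25 | sodium vinylalanate: five-membered ring O7–Al–C5=C6–C7, aluminium carrying two 2-methoxyethoxy groups | CC(C)(C)[Si](C)(C)O[C@H]1C=C[C@@]([C@H](O[Si](C)(C)C(C)(C)C)C=C)(C)[C@H]([C@H]1C)[C@@H](O[Si](C)(C)C(C)(C)C)C2(SCCCS2)[C@H]3O[Al-](OCCOC)(OCCOC)C(C)=C3.[Na+] | intermediate (not isolated)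
26 | (7S,5Z)-5-iodo allylic alcohol | CC(C)(C)[Si](C)(C)O[C@H]1C=C[C@@]([C@H](O[Si](C)(C)C(C)(C)C)C=C)(C)[C@H]([C@H]1C)[C@@H](O[Si](C)(C)C(C)(C)C)C2(SCCCS2)[C@@H](O)/C=C(/C)I | intermediate
27 | 2-bromopropanoyl bromide (racemic) | CC(Br)C(Br)=O | starting material
28 | 7-O-(2-bromopropanoyl) ester of 26, both CHBr epimers | CC(C)(C)[Si](C)(C)O[C@H]1C=C[C@@]([C@H](O[Si](C)(C)C(C)(C)C)C=C)(C)[C@H]([C@H]1C)[C@@H](O[Si](C)(C)C(C)(C)C)C2(SCCCS2)[C@@H](OC(=O)C(C)Br)/C=C(/C)I | intermediate
29 | C8 ketone (α-acyloxy ketone) | CC(C)(C)[Si](C)(C)O[C@H]1C=C[C@@]([C@H](O[Si](C)(C)C(C)(C)C)C=C)(C)[C@H]([C@H]1C)[C@@H](O[Si](C)(C)C(C)(C)C)C(=O)[C@@H](OC(=O)C(C)Br)/C=C(/C)I | intermediate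
30 | (7S,8S,17R)-8-hydroxy-17-methyl γ-lactone with the Z iodoalkenyl group on C7 | CC(C)(C)[Si](C)(C)O[C@H]1C=C[C@@]([C@H](O[Si](C)(C)C(C)(C)C)C=C)(C)[C@H]([C@H]1C)[C@@H](O[Si](C)(C)C(C)(C)C)[C@@]2(O)[C@H](/C=C(/C)I)OC(=O)[C@@H]2C | intermediate
31 | C4 (9-borabicyclo[3.3.1]nonan-9-yl) borane of 30 | CC(C)(C)[Si](C)(C)O[C@H]1C=C[C@@]([C@H](O[Si](C)(C)C(C)(C)C)CCB2C3CCCC2CCC3)(C)[C@H]([C@H]1C)[C@@H](O[Si](C)(C)C(C)(C)C)[C@@]2(O)[C@H](/C=C(/C)I)OC(=O)[C@@H]2C | intermediate (not isolated)
32 | 12-epi tricycle, 2,9,12-tris-O-TBS, all other centres as in the target | CC(C)(C)[Si](C)(C)O[C@H]1C=C[C@@]2(C)[C@H]([C@H]1C)[C@@H](O[Si](C)(C)C(C)(C)C)[C@@]1(O)[C@H](/C=C(/C)CC[C@H]2O[Si](C)(C)C(C)(C)C)OC(=O)[C@@H]1C | intermediate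
33 | 12-epi tetraol (hydroxyls at C2, C8, C9, C12) | O[C@H]1C=C[C@@]2(C)[C@H]([C@H]1C)[C@@H](O)[C@@]1(O)[C@H](/C=C(/C)CC[C@H]2O)OC(=O)[C@@H]1C | intermediate
34 | 12-O-butanoyl triol with the natural 12R configuration | CCCC(=O)O[C@@H]1C=C[C@@]2(C)[C@H]([C@H]1C)[C@@H](O)[C@@]1(O)[C@H](/C=C(/C)CC[C@H]2O)OC(=O)[C@@H]1C | intermediate
35 | CNP0211702.1 | CCCC(=O)O[C@@H]1C=C[C@@]2(C)[C@H]([C@H]1C)[C@@H](OC(C)=O)[C@@]1(O)[C@H](/C=C(/C)CC[C@H]2OC(C)=O)OC(=O)[C@@H]1C | target

Total step count: 25. Longest linear sequence: 24 steps (1 → 2 → 6 → … → 35; the branch 3 + 4 → 5 is equally long).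

Steps most likely to fail

Step 3. The endo-formyl transition state, which has only H10 under the diene and benefits from secondary orbital overlap, may compete with or override the exo mode, so that the C20 methyl would come out on the α face, trans to C9. The fallback sets C11 after the cycloaddition by kinetic protonation instead of by the cycloaddition topology. Setting out from 2 and 5, the endo adduct F1 is carried through the operations of steps 4 to 9 without change, passing the ethynyl carbinols F2, the ethynyl ketone F3, the 2R propargylic alcohol F4, the 2R allylic alcohol F5, the silyl ether F6 and the 11-epi enone F7. F7 is deprotonated at C11 with LiN(i-Pr)2 in THF at −78 °C to the cross-conjugated lithium dienolate F8. Allylic strain with the C20 methyl holds the C10 CH2OTBS arm axial on the β face, so protonation at −78 °C with 2,6-di-tert-butylphenol should come from the α face and return the route to enone 13.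

Step 22. With the trans-fused lactone already in place the two chain ends may be held apart, so that intermolecular coupling, protodeboronation or opening of the allylic lactone by zerovalent palladium and base outrun ring closure. The fallback closes the ten-membered ring before the lactone. Setting out from 26, hydroboration with 9-BBN gives the alkylborane F9, which is cyclised under the same palladium conditions to the dithiane-bearing cyclodecenol F10. Acylation with 27 then gives the macrocyclic bromopropanoate F11, PhI(OCOCF3)2 in aqueous MeCN gives the macrocyclic ketone F12, and the SmI2 Reformatsky reaction closes the lactone across the preformed ring to rejoin the route at 32.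

Step 21. Electron transfer to the C8 ketone with loss of the C7 acyloxy group (reductive C–O cleavage next to the carbonyl) may compete with enolate formation, or the aldol may deliver the C17 epimer. The fallback is a copper hydride reductive aldol cyclisation, which makes the enolate by conjugate reduction instead of by electron transfer. Setting out from 26, acryloyl chloride and pyridine give the acrylate F13, and PhI(OCOCF3)2 in aqueous MeCN gives the keto acrylate F14. Cu(OAc)2·H2O (cat.), 1,1'-bis(diphenylphosphino)ferrocene and (Me2HSi)2O in THF then reduce the acrylate to a Z copper enolate that adds to the C8 ketone through a chair-like transition state, placing the C18 methyl cis to the C8 hydroxyl and rejoining the route at 30.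

Further compounds
F1 | step 3 | endo adduct (11-epi-6) | CC(C)(C)[Si](C)(C)OC1=CC[C@@](C=O)(C)[C@H]([C@@H]1C)CO[Si](C)(C)C(C)(C)C
F2 | step 3 | ethynyl carbinols (11-epi-8, both C2 epimers) | CC(C)(C)[Si](C)(C)OC1=CC[C@@](C(O)C#C)(C)[C@H]([C@@H]1C)CO[Si](C)(C)C(C)(C)C
F3 | step 3 | ethynyl ketone (11-epi-9) | CC(C)(C)[Si](C)(C)OC1=CC[C@@](C(=O)C#C)(C)[C@H]([C@@H]1C)CO[Si](C)(C)C(C)(C)C
F4 | step 3 | 2R propargylic alcohol (11-epi-10) | CC(C)(C)[Si](C)(C)OC1=CC[C@@]([C@H](O)C#C)(C)[C@H]([C@@H]1C)CO[Si](C)(C)C(C)(C)C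
F5 | step 3 | 2R allylic alcohol (11-epi-11) | CC(C)(C)[Si](C)(C)OC1=CC[C@@]([C@H](O)C=C)(C)[C@H]([C@@H]1C)CO[Si](C)(C)C(C)(C)C
F6 | step 3 | silyl ether (11-epi-12) | CC(C)(C)[Si](C)(C)OC1=CC[C@@]([C@H](O[Si](C)(C)C(C)(C)C)C=C)(C)[C@H]([C@@H]1C)CO[Si](C)(C)C(C)(C)C
F7 | step 3 | 11-epi enone (11-epi-13) | O=C1C=C[C@@]([C@H](O[Si](C)(C)C(C)(C)C)C=C)(C)[C@H]([C@@H]1C)CO[Si](C)(C)C(C)(C)C
F8 | step 3 | cross-conjugated lithium dienolate (C11=C12–OLi) | [Li+].[O-]C=1C=C[C@@]([C@H](O[Si](C)(C)C(C)(C)C)C=C)(C)[C@H](C1C)CO[Si](C)(C)C(C)(C)C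
F9 | step 22 | alkylborane of 26 (boron on C4) | CC(C)(C)[Si](C)(C)O[C@H]1C=C[C@@]([C@H](O[Si](C)(C)C(C)(C)C)CCB2C3CCCC2CCC3)(C)[C@H]([C@H]1C)[C@@H](O[Si](C)(C)C(C)(C)C)C2(SCCCS2)[C@@H](O)/C=C(/C)I
F10 | step 22 | dithiane-bearing cyclodecenol (ten-membered ring closed, C7 hydroxyl free) | CC(C)(C)[Si](C)(C)O[C@H]1C=C[C@@]2(C)[C@H]([C@H]1C)[C@@H](O[Si](C)(C)C(C)(C)C)C1(SCCCS1)[C@@H](O)/C=C(/C)CC[C@H]2O[Si](C)(C)C(C)(C)C
F11 | step 22 | macrocyclic bromopropanoate | CC(C)(C)[Si](C)(C)O[C@H]1C=C[C@@]2(C)[C@H]([C@H]1C)[C@@H](O[Si](C)(C)C(C)(C)C)C1(SCCCS1)[C@@H](OC(=O)C(C)Br)/C=C(/C)CC[C@H]2O[Si](C)(C)C(C)(C)C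
F12 | step 22 | macrocyclic ketone (C8 ketone, C7 bromopropanoate) | CC(C)(C)[Si](C)(C)O[C@H]1C=C[C@@]2(C)[C@H]([C@H]1C)[C@@H](O[Si](C)(C)C(C)(C)C)C(=O)[C@@H](OC(=O)C(C)Br)/C=C(/C)CC[C@H]2O[Si](C)(C)C(C)(C)C
F13 | step 21 | acrylate of 26 | CC(C)(C)[Si](C)(C)O[C@H]1C=C[C@@]([C@H](O[Si](C)(C)C(C)(C)C)C=C)(C)[C@H]([C@H]1C)[C@@H](O[Si](C)(C)C(C)(C)C)C2(SCCCS2)[C@@H](OC(=O)C=C)/C=C(/C)I
F14 | step 21 | keto acrylate (C8 ketone, C7 acrylate) | CC(C)(C)[Si](C)(C)O[C@H]1C=C[C@@]([C@H](O[Si](C)(C)C(C)(C)C)C=C)(C)[C@H]([C@H]1C)[C@@H](O[Si](C)(C)C(C)(C)C)C(=O)[C@@H](OC(=O)C=C)/C=C(/C)I
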